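**Retrosynthetic overview**

- The strategy rests on the oxygen pattern of the benzene ring: C1 carries the side chain, C2 an acetoxy group flanked by C1 and C3, C3 a methoxy group, C5 a free hydroxyl para to C2, and C4 and C6 are CH. This is a hydroquinone acylated only on its hindered oxygen.
- That pattern is what a 4-acetoxy-4-alkenyl-3-methoxycyclobutenone unfolds into. The arene is opened across the C5–C6 bond (retro-6π) and the resulting dienylketene is folded back to the four-membered ring (retro-4π). The benzene ring is the only ring formed, in the last step.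
- The cyclobutenone is cut at the bond between its acetoxy-bearing carbon and the alkenyl group: an alkenyllithium alkoxide adds to 3-methoxycyclobut-3-ene-1,2-dione (from dimethyl squarate), and both alkoxides are acetylated in the same flask.
- The alkenyl iodide comes from (R)-epichlorohydrin by decyl Grignard opening, acetylide opening of the derived epoxide and Markovnikov HI addition. The only stereocentre of the target is bought with the chiral pool and never touched.

Key step: step 7

Remark on the chemistry: the cyclobutenone precursor is formed and used as a mixture of both configurations at the ring carbon bearing the acetoxy group, because that carbon becomes aromatic in step 7. Decylmagnesium bromide and lithium acetylide–ethylenediamine complex are taken as purchased reagents.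

**Route**

Step 1
Reactants: 1 dimethyl squarate (3,4-dimethoxycyclobut-3-ene-1,2-dione)
Product: 2 4-hydroxy-2,3-dimethoxycyclobut-2-en-1-one (racemic)
Conditions: LiAlH(OtBu)3 (1.05 equiv), THF, –78 °C; aq. work-up
Reagents that add atoms: none
Why: The hindered alkoxyaluminium hydride should deliver a single hydride 1,2 to one of the two equivalent carbonyl groups of the squarate at low temperature and stop at the hydroxycyclobutenone (chemoselective carbonyl reduction).

Step 2
Reactants: 2 4-hydroxy-2,3-dimethoxycyclobut-2-en-1-one
Product: 3 3-methoxycyclobut-3-ene-1,2-dione (methyl semisquarate)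
Conditions: conc. HCl (cat.), CH2Cl2, 23 °C
Reagents that add atoms: water, O
Why: Acid-promoted allylic transposition as used for semisquarate esters: ionisation of the C4 hydroxyl gives a cyclobutenyl cation stabilised by the C2 methoxy group, water adds at C2 and the hemiketal expels methanol to leave the 1,2-dione.

Step 3
Reactants: 4 (R)-epichlorohydrin; 5 decylmagnesium bromide
Product: 6 (R)-1-chlorotridecan-2-ol
Conditions: CuI (10 mol %), THF, –40 → 0 °C; aq. NH4Cl
Reagents that add atoms: none
Why: Copper-catalysed Grignard opening of a terminal epoxide: the organocopper species should attack the unsubstituted epoxide carbon much faster than it displaces the primary chloride, and since no bond to the stereocentre is broken the configuration of 4 is carried over (the descriptor stays R).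

Step 4
Reactants: 6 (R)-1-chlorotridecan-2-ol
Product: 8 (R)-pentadec-1-yn-4-ol, via epoxide (R)-2-undecyloxirane 7 (not isolated)
Conditions: HC≡CLi·H2NCH2CH2NH2 (3 equiv), DMSO, 0 → 23 °C
Reagents that add atoms: lithium acetylide–ethylenediamine complex, [Li+].[C-]#C.NCCN
Why: The first equivalent of acetylide acts as base and closes the chlorohydrin to the epoxide (intramolecular Williamson etherification), which a second equivalent opens by SN2 attack at the terminal carbon; the stereocentre is a spectator in both events.

Step 5
Reactants: 8 (R)-pentadec-1-yn-4-ol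
Product: 9 (R)-2-iodopentadec-1-en-4-ol
Conditions: NaI, TMSCl, H2O, MeCN, 23 °C; aq. Na2S2O3
Reagents that add atoms: sodium iodide, [Na+].[I-]
Why: HI generated in the flask should add once to the terminal alkyne in the Markovnikov sense to give the 2-iodo-1-alkene, a hydroiodination that tolerates a free homopropargylic hydroxyl (silylated in passing and released on work-up).

Step 6
Reactants: 9 (R)-2-iodopentadec-1-en-4-ol; 3 3-methoxycyclobut-3-ene-1,2-dione
Product: 12 4-acetoxy-4-[(4R)-4-acetoxypentadec-1-en-2-yl]-3-methoxycyclobut-2-en-1-one (both epimers at ring C4), via dilithio species 10 (not isolated), via dilithium dialkoxide 11 (not isolated)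
Conditions: MeLi (1.0 equiv), Et2O, –78 °C; t-BuLi (2.0 equiv), –78 °C; cannulated into 3 (1.2 equiv), THF, –78 °C; Ac2O (5 equiv), –78 → 0 °C
Reagents that add atoms: acetic anhydride, CC(=O)OC(C)=O
Why: Deprotonation followed by iodine–lithium exchange should give the alkenyllithium alkoxide, which adds 1,2 to the more electrophilic carbonyl of 3 (the one next to the methoxy-bearing carbon; the other is deactivated as a vinylogous ester), and both lithium alkoxides are then O-acetylated in the flask by Ac2O; the new quaternary ring carbon forms without control, which is harmless.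

Step 7
Reactants: 12 4-acetoxy-4-[(4R)-4-acetoxypentadec-1-en-2-yl]-3-methoxycyclobut-2-en-1-one
Product: 15 (R)-1-(2-acetoxy-5-hydroxy-3-methoxyphenyl)tridecan-2-yl acetate (target), via dienylketene 13 (not isolated), via cyclohexadienone 14 (not isolated)
Conditions: PhMe (0.01 M, degassed), 110 °C, Ar
Reagents that add atoms: none
Why: Heating should break the C1–C4 bond of the cyclobutenone in a conrotatory 4π electrocyclic opening to the dienylketene, whose ketene carbon then bonds to the terminal CH2 of the 1,1-disubstituted alkene in a thermal disrotatory 6π electrocyclisation (the mode by which the six-membered ring closes) to give the cyclohexa-2,4-dienone, which enolises to the phenol. The closest known reaction type is the Moore rearrangement of 4-alkenyl-4-oxycyclobutenones to hydroquinone derivatives, here run on the O-acetylated adduct. By the atom mapping the cyclobutenone carbonyl becomes C5–OH, the ring CH becomes C4, the methoxy carbon C3, the acetoxy carbon C2 and the two alkene carbons C1 and C6, so the acetate arrives on the hindered oxygen without any differentiation of a hydroquinone. No stereocentre is formed, the epimeric ring carbon of 12 becomes sp2, and the side-chain centre is remote from the reacting π system and not enolisable. The step needs torquoselectivity: the acetoxy oxygen, a lone-pair donor, should rotate outward so that the alkenyl group turns inward next to the ketene, and because ring opening is reversible a ketene of the wrong geometry can close back and re-enter the productive channel. High dilution in a non-nucleophilic solvent should keep the ketene from acylating the phenol of product already formed.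

**Compound list**

1 | dimethyl squarate (3,4-dimethoxycyclobut-3-ene-1,2-dione) | COC1=C(OC)C(=O)C1=O | starting material
2 | 4-hydroxy-2,3-dimethoxycyclobut-2-en-1-one (racemic) | COC1=C(OC)C(O)C1=O | intermediate
3 | 3-methoxycyclobut-3-ene-1,2-dione | COC1=CC(=O)C1=O | intermediate
4 | (R)-epichlorohydrin | ClC[C@H]1CO1 | starting material
5 | decylmagnesium bromide | CCCCCCCCCC[Mg]Br | starting material
6 | (R)-1-chlorotridecan-2-ol | CCCCCCCCCCC[C@H](CCl)O | intermediate
7 | (R)-2-undecyloxirane | CCCCCCCCCCC[C@@H]1CO1 | intermediate
8 | (R)-pentadec-1-yn-4-ol | CCCCCCCCCCC[C@H](CC#C)O | intermediate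
9 | (R)-2-iodopentadec-1-en-4-ol | CCCCCCCCCCC[C@H](CC(I)=C)O | intermediate
10 | lithium (R)-2-lithiopentadec-1-en-4-olate | CCCCCCCCCCC[C@H](CC([Li])=C)O[Li] | intermediate
11 | dilithium dialkoxide of 4-hydroxy-4-[(4R)-4-hydroxypentadec-1-en-2-yl]-3-methoxycyclobut-2-en-1-one | CCCCCCCCCCC[C@H](CC(=C)C1(O[Li])C(OC)=CC1=O)O[Li] | intermediate
12 | 4-acetoxy-4-[(4R)-4-acetoxypentadec-1-en-2-yl]-3-methoxycyclobut-2-en-1-one (both epimers at ring C4) | CCCCCCCCCCC[C@H](CC(=C)C1(OC(C)=O)C(OC)=CC1=O)OC(C)=O | intermediate
13 | (R,Z)-dienylketene: 4-acetoxy-3-methoxy-5-methylene-7-acetoxyoctadeca-1,3-dien-1-one | CCCCCCCCCCC[C@H](CC(=C)/C(OC(C)=O)=C(OC)\C=C=O)OC(C)=O | intermediate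
14 | (R)-1-(2-acetoxy-3-methoxy-5-oxocyclohexa-1,3-dien-1-yl)tridecan-2-yl acetate | CCCCCCCCCCC[C@H](CC1=C(OC(C)=O)C(OC)=CC(=O)C1)OC(C)=O | intermediate
15 | (R)-1-(2-acetoxy-5-hydroxy-3-methoxyphenyl)tridecan-2-yl acetate | CCCCCCCCCCC[C@H](Cc1cc(O)cc(OC)c1OC(C)=O)OC(C)=O | target

**Step count**

Total: 7 steps. Longest linear sequence: 5 steps (steps 3, 4, 5, 6, 7 from (R)-epichlorohydrin); the squarate branch contributes steps 1 and 2 and joins at step 6.

**Steps most likely to fail**

Step 7. The acetoxy group may in part rotate inward during ring opening, or the ketene may be intercepted (by the ester carbonyl, or by the phenol of product already formed) faster than it closes, so that material is diverted from the 6π closure. The fallback runs the ring expansion on the free tertiary alcohol, the classical substrate whose hydroxyl rotates outward most strongly, and places the aryl acetate afterwards by way of a silyl ether.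
- It sets out from 9. The dilithio species 10 is added to 3 as in step 6 but quenched with aq. NH4Cl to give 4-hydroxy-4-[(4R)-4-hydroxypentadec-1-en-2-yl]-3-methoxycyclobut-2-en-1-one F1.
- Ac2O in pyridine at 0 °C without DMAP should acetylate only the secondary hydroxyl to give (4R)-2-(1-hydroxy-2-methoxy-4-oxocyclobut-2-en-1-yl)pentadec-1-en-4-yl acetate F2.
- Heating in degassed toluene at 110 °C under argon should give the hydroquinone (R)-1-(2,5-dihydroxy-3-methoxyphenyl)tridecan-2-yl acetate F3.
- TBSCl and imidazole should silylate the C5 hydroxyl, which lies between two ring hydrogens, in preference to the C2 hydroxyl between the methoxy group and the side chain, giving (R)-1-[5-(tert-butyldimethylsilyloxy)-2-hydroxy-3-methoxyphenyl]tridecan-2-yl acetate F4.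
- Ac2O, Et3N and DMAP then acetylate the remaining phenol to (R)-1-[2-acetoxy-5-(tert-butyldimethylsilyloxy)-3-methoxyphenyl]tridecan-2-yl acetate F5.
- HF·pyridine in THF removes the silyl group and the route is rejoined at the target 15.

Step 6. The dilithio species may aggregate and add sluggishly, the side-chain alkoxide may displace the ring methoxy group of the adduct intramolecularly, or the hindered tertiary alkoxide may be acetylated incompletely. The fallback masks the secondary hydroxyl so that a simple monolithium reagent is used and the two acetates are put on in separate operations.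
- It sets out from 9. TESCl and imidazole give (R)-triethyl[(2-iodopentadec-1-en-4-yl)oxy]silane F6.
- Iodine–lithium exchange with t-BuLi (2 equiv) in Et2O at –78 °C, addition to 3 and an Ac2O quench give 4-acetoxy-3-methoxy-4-[(4R)-4-(triethylsilyloxy)pentadec-1-en-2-yl]cyclobut-2-en-1-one F7.
- HF·pyridine buffered with pyridine in THF at 0 °C frees the secondary alcohol, 4-acetoxy-4-[(4R)-4-hydroxypentadec-1-en-2-yl]-3-methoxycyclobut-2-en-1-one F8.
- Ac2O, DMAP and pyridine convert it into 12, where the route is rejoined.

Step 5. HI may add a second time to give the geminal diiodide, or the acidic iodide medium may substitute or eliminate at the secondary carbinol. The fallback replaces HI addition by syn-bromoboration and protodeboronation on the silyl-protected alkyne.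
- It sets out from 8. TBDPSCl and imidazole give (R)-tert-butyl(pentadec-1-yn-4-yloxy)diphenylsilane F9.
- B-bromo-9-BBN in CH2Cl2 at 0 °C followed by AcOH should give the 2-bromo-1-alkene (R)-[(2-bromopentadec-1-en-4-yl)oxy](tert-butyl)diphenylsilane F10.
- TBAF buffered with AcOH in THF gives (R)-2-bromopentadec-1-en-4-ol F11.
- MeLi then t-BuLi as in step 6 convert it into the same dilithio species 10, where the route is rejoined.

**Further compounds**

F1 | step 7 | 4-hydroxy-4-[(4R)-4-hydroxypentadec-1-en-2-yl]-3-methoxycyclobut-2-en-1-one | CCCCCCCCCCC[C@H](CC(=C)C1(O)C(OC)=CC1=O)O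
F2 | step 7 | (4R)-2-(1-hydroxy-2-methoxy-4-oxocyclobut-2-en-1-yl)pentadec-1-en-4-yl acetate | CCCCCCCCCCC[C@H](CC(=C)C1(O)C(OC)=CC1=O)OC(C)=O
F3 | step 7 | (R)-1-(2,5-dihydroxy-3-methoxyphenyl)tridecan-2-yl acetate | CCCCCCCCCCC[C@H](Cc1cc(O)cc(OC)c1O)OC(C)=O
F4 | step 7 | (R)-1-[5-(tert-butyldimethylsilyloxy)-2-hydroxy-3-methoxyphenyl]tridecan-2-yl acetate | CCCCCCCCCCC[C@H](Cc1cc(O[Si](C)(C)C(C)(C)C)cc(OC)c1O)OC(C)=O
F5 | step 7 | (R)-1-[2-acetoxy-5-(tert-butyldimethylsilyloxy)-3-methoxyphenyl]tridecan-2-yl acetate | CCCCCCCCCCC[C@H](Cc1cc(O[Si](C)(C)C(C)(C)C)cc(OC)c1OC(C)=O)OC(C)=O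
F6 | step 6 | (R)-triethyl[(2-iodopentadec-1-en-4-yl)oxy]silane | CCCCCCCCCCC[C@H](CC(I)=C)O[Si](CC)(CC)CC
F7 | step 6 | 4-acetoxy-3-methoxy-4-[(4R)-4-(triethylsilyloxy)pentadec-1-en-2-yl]cyclobut-2-en-1-one | CCCCCCCCCCC[C@H](CC(=C)C1(OC(C)=O)C(OC)=CC1=O)O[Si](CC)(CC)CC
F8 | step 6 | 4-acetoxy-4-[(4R)-4-hydroxypentadec-1-en-2-yl]-3-methoxycyclobut-2-en-1-one | CCCCCCCCCCC[C@H](CC(=C)C1(OC(C)=O)C(OC)=CC1=O)O
F9 | step 5 | (R)-tert-butyl(pentadec-1-yn-4-yloxy)diphenylsilane | CCCCCCCCCCC[C@H](CC#C)O[Si](c1ccccc1)(c1ccccc1)C(C)(C)C
F10 | step 5 | (R)-[(2-bromopentadec-1-en-4-yl)oxy](tert-butyl)diphenylsilane | CCCCCCCCCCC[C@H](CC(Br)=C)O[Si](c1ccccc1)(c1ccccc1)C(C)(C)C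
F11 | step 5 | (R)-2-bromopentadec-1-en-4-ol | CCCCCCCCCCC[C@H](CC(Br)=C)O
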